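**Retrosynthetic overview** (target numbered as a chroman-4-one: O1, C2, C3, C4, C4a, C5–C8, C8a)
1. Methyl ester and C7–OH ⇐ methanolysis of a temporary six-membered lactone (C7–O joined to the acid of the C8 side chain); C6 prenyl and C5–OH ⇐ aromatic Claisen shift of a 1,1-dimethylallyl ether on the C5 oxygen.
2. Pyranone ring (O1–C2–C3–C4) ⇐ salicylaldehyde (CHO on C4a, free OH on C8a) + but-2-yne: the aldehyde C–H adds across the alkyne (C4–C3), then the phenol closes O1–C2; C2 under catalyst control, C3 by equilibration.
3. Enabling feature: O1 and the C4 carbonyl carbon sit on the adjacent ring carbons C8a and C4a, so C2–C3 is one alkyne inserted between the C–H and O–H of an ortho-hydroxy aldehyde; the same phenol chelates the metal and closes the ring, and C3–H, α to the C4 ketone, lets both C3 epimers drain into the trans isomer.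
4. Salicylaldehyde ⇐ ortho-formylation next to the only free phenol of a lactone whose C5 oxygen carries the propargyl ether (blocking group and latent prenyl); lactone ⇐ phloroglucinol + (E)-hex-2-enal (iminium Friedel–Crafts alkylation sets the benzylic centre).
5. Ring order: benzene ring bought; temporary lactone ring (steps 1–2); pyranone ring last (step 6); no ring is formed afterwards.

Key step: step 6

Remark: intermediates 3–11 are named as chroman-2-ones; their O1, C4a, C5–OH, C6, C7–O and C8 become C7–O, C8, O1, C4a, C5–O and C6 of the target.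

**Step 1**
Reactants: 1 phloroglucinol (benzene-1,3,5-triol); 2 (E)-hex-2-enal
Product: 3 (4R)-4-propylchromane-2,5,7-triol (lactol as its anomeric mixture)
Conditions: (S)-α,α-diphenylprolinol trimethylsilyl ether (20 mol%), PhCO2H (20 mol%), 1 (3 equiv), MeCN, 0 °C to 20 °C
Reagents that add atoms: (E)-hex-2-enal, CCC/C=C/C=O
Why: Iminium activation of the enal (organocatalytic Friedel–Crafts alkylation followed by hemiacetalisation) lets the arene add to the β-carbon from the face not shielded by the diphenyl(silyloxy)methyl group of the E,s-trans iminium ion, which for the S catalyst should set the benzylic centre as R; the threefold symmetry of 1 makes all positions equivalent and its excess suppresses a second alkylation.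

**Step 2**
Reactants: 3 (4R)-4-propylchromane-2,5,7-triol
Product: 4 (4R)-5,7-dihydroxy-4-propylchroman-2-one
Conditions: [Cp*IrCl2]2 (2 mol%), K2CO3 (10 mol%), acetone, 40 °C
Reagents that add atoms: none
Why: Oppenauer-type transfer dehydrogenation of the lactol to the lactone, with acetone as hydrogen acceptor, uses no electrophilic oxidant, so the oxidation-prone resorcinol unit and the stereocentre should stay untouched.

**Step 3**
Reactants: 4 (4R)-5,7-dihydroxy-4-propylchroman-2-one; 5 3-chloro-3-methylbut-1-yne
Product: 6 (4R)-5-hydroxy-7-[(2-methylbut-3-yn-2-yl)oxy]-4-propylchroman-2-one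
Conditions: 5 (1.1 equiv), K2CO3 (1.2 equiv), KI (0.2 equiv), CuI (5 mol%), acetone, 40 °C, N2
Reagents that add atoms: 3-chloro-3-methylbut-1-yne, CC(C)(Cl)C#C
Why: Copper-assisted propargylic etherification (Williamson type, through a tertiary allenylidene-like electrophile) should prefer the C7 hydroxyl, which has two ortho hydrogens, over the C5 hydroxyl, which is flanked by the ring-fusion carbon and lies peri to the propyl-bearing C4; the bulky ether blocks this oxygen and stores the later prenyl group.

**Step 4**
Reactants: 6 (4R)-5-hydroxy-7-[(2-methylbut-3-yn-2-yl)oxy]-4-propylchroman-2-one; 7 paraformaldehyde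
Product: 8 (4R)-5-hydroxy-7-[(2-methylbut-3-yn-2-yl)oxy]-2-oxo-4-propylchromane-6-carbaldehyde
Conditions: MgCl2 (2 equiv), Et3N (4 equiv), (CH2O)n (6 equiv), THF, 65 °C; dilute HCl work-up
Reagents that add atoms: formaldehyde (from paraformaldehyde), C=O
Why: Casnati–Skattebøl ortho-formylation delivers formaldehyde within the magnesium phenoxide, so the formyl group can only enter at C6, the single free position ortho to the single free phenol, a second equivalent of formaldehyde oxidising the intermediate benzylic alkoxide; the non-acidic conditions should spare the tertiary propargyl ether and the lactone.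

**Step 5**
Reactants: 8 (4R)-5-hydroxy-7-[(2-methylbut-3-yn-2-yl)oxy]-2-oxo-4-propylchromane-6-carbaldehyde
Product: 9 (4R)-5-hydroxy-7-[(2-methylbut-3-en-2-yl)oxy]-2-oxo-4-propylchromane-6-carbaldehyde
Conditions: H2 (1 atm), Pd/CaCO3 poisoned with Pb(OAc)2 (Lindlar catalyst), quinoline, EtOAc, 20 °C
Reagents that add atoms: none
Why: Lindlar semi-hydrogenation should stop at the terminal alkene and give the 1,1-dimethylallyl ether needed for the later [3,3] shift, while the aryl aldehyde and the lactone are not reduced.

**Step 6**
Reactants: 9 (4R)-5-hydroxy-7-[(2-methylbut-3-en-2-yl)oxy]-2-oxo-4-propylchromane-6-carbaldehyde; 10 but-2-yne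
Product: 13 (2S,3S,10R)-2,3-dimethyl-5-[(2-methylbut-3-en-2-yl)oxy]-10-propyl-2,3,9,10-tetrahydro-4H,8H-pyrano[2,3-f]chromene-4,8-dione, via tigloyl enone 11 (not isolated), via cis-chromanone 12 (not isolated)
Conditions: [Rh(cod)Cl]2 (2.5 mol%), 1,1'-bis(diphenylphosphino)ferrocene (5.5 mol%), Na2CO3 (10 mol%), but-2-yne (5 equiv), toluene, sealed tube, 60 °C; filter through Celite; quinidine (30 mol%), 20 °C; then Et3N (2 equiv), 40 °C
Reagents that add atoms: but-2-yne, CC#CC
Why: The phenol next to the formyl group binds rhodium as a phenoxide, so that oxidative addition into the aldehyde C–H bond, syn insertion of but-2-yne and reductive elimination give the E-configured tigloyl ketone 11, whose phenol, deprotonated by the quinuclidine nitrogen of quinidine while the C9 hydroxyl of the catalyst binds the carbonyl group, adds to the β-carbon. The closest known reaction types are the rhodium-catalysed tandem alkyne hydroacylation/oxa-Michael addition of salicylaldehydes to trans-2,3-disubstituted chroman-4-ones and the cinchona-alkaloid-catalysed enantioselective oxa-Michael cyclisation of ortho-tigloylphenols. The pyranone ring is closed by a 6-endo-trig conjugate addition that forms O1–C2 after the intermolecular union C4–C3. C2 is set by the catalyst (quinine gives the R-configured ether carbon in related tigloylphenols, so its pseudoenantiomer quinidine should give 2S), whereas C3 is set by the substrate under thermodynamic control: Et3N equilibrates the kinetic mixture of 12 and 13 through the enol to the trans-2,3-diequatorial isomer 13, so both C3 epimers converge. The step needs the right ring oxygen, intermolecular rather than intramolecular hydroacylation and a C2 centre that survives the equilibration; these are secured by the single free phenol (the second ortho oxygen is blocked as the tertiary allyl ether, the third is held in the lactone), by the phenoxide chelate that holds rhodium on the side remote from the alkene of the ether, and by the endocyclic C2–O1 bond lying near the nodal plane of the chromanone enolate, which should make retro-addition slower than reprotonation. Keeping all stages at or below 60 °C should prevent a premature [3,3] shift of the tertiary allyl ether.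

**Step 7**
Reactants: 13 (2S,3S,10R)-2,3-dimethyl-5-[(2-methylbut-3-en-2-yl)oxy]-10-propyl-2,3,9,10-tetrahydro-4H,8H-pyrano[2,3-f]chromene-4,8-dione
Product: 14 (2S,3S,10R)-5-hydroxy-2,3-dimethyl-6-(3-methylbut-2-en-1-yl)-10-propyl-2,3,9,10-tetrahydro-4H,8H-pyrano[2,3-f]chromene-4,8-dione
Conditions: toluene (degassed), 110 °C
Reagents that add atoms: none
Why: Aromatic Claisen rearrangement of the 1,1-dimethylallyl aryl ether through a chair transition state transfers the allyl unit with allylic inversion to C6, the only free ortho position, so the prenyl group appears there and rearomatisation frees the C5 hydroxyl, now hydrogen-bonded to the C4 ketone; no stereocentre is involved.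

**Step 8**
Reactants: 14 (2S,3S,10R)-5-hydroxy-2,3-dimethyl-6-(3-methylbut-2-en-1-yl)-10-propyl-2,3,9,10-tetrahydro-4H,8H-pyrano[2,3-f]chromene-4,8-dione; 15 methanol
Product: 16 methyl (3R)-3-[(2S,3S)-5,7-dihydroxy-2,3-dimethyl-6-(3-methylbut-2-en-1-yl)-4-oxo-3,4-dihydro-2H-chromen-8-yl]hexanoate
Conditions: MeOH, Et3N (2 equiv), 20 °C; pH 6 buffer work-up, concentration below 30 °C
Reagents that add atoms: methanol, CO
Why: Amine-catalysed methanolysis (transesterification) of the activated aryl lactone is driven by methanol as solvent and should release the C7 phenol and the methyl ester, while the partly ionised phenols of the product lower the acidity of C3–H and so protect the C2 and C3 centres.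

**Compound list**
1 | phloroglucinol (benzene-1,3,5-triol) | Oc1cc(O)cc(O)c1 | starting material
2 | (E)-hex-2-enal | CCC/C=C/C=O | starting material
3 | (4R)-4-propylchromane-2,5,7-triol (lactol as its anomeric mixture) | CCC[C@@H]1CC(O)Oc2cc(O)cc(O)c21 | intermediate
4 | (4R)-5,7-dihydroxy-4-propylchroman-2-one | CCC[C@@H]1CC(=O)Oc2cc(O)cc(O)c21 | intermediate
5 | 3-chloro-3-methylbut-1-yne | CC(C)(Cl)C#C | starting material
6 | (4R)-5-hydroxy-7-[(2-methylbut-3-yn-2-yl)oxy]-4-propylchroman-2-one | CCC[C@@H]1CC(=O)Oc2cc(OC(C)(C)C#C)cc(O)c21 | intermediate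
7 | paraformaldehyde (formaldehyde source) | C=O | starting material
8 | (4R)-5-hydroxy-7-[(2-methylbut-3-yn-2-yl)oxy]-2-oxo-4-propylchromane-6-carbaldehyde | CCC[C@@H]1CC(=O)Oc2cc(OC(C)(C)C#C)c(C=O)c(O)c21 | intermediate
9 | (4R)-5-hydroxy-7-[(2-methylbut-3-en-2-yl)oxy]-2-oxo-4-propylchromane-6-carbaldehyde | CCC[C@@H]1CC(=O)Oc2cc(OC(C)(C)C=C)c(C=O)c(O)c21 | intermediate
10 | but-2-yne | CC#CC | starting material
11 | (4R)-5-hydroxy-6-[(2E)-2-methylbut-2-enoyl]-7-[(2-methylbut-3-en-2-yl)oxy]-4-propylchroman-2-one | CCC[C@@H]1CC(=O)Oc2cc(OC(C)(C)C=C)c(C(=O)/C(C)=C/C)c(O)c21 | intermediate (not isolated)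
12 | (2S,3R,10R)-2,3-dimethyl-5-[(2-methylbut-3-en-2-yl)oxy]-10-propyl-2,3,9,10-tetrahydro-4H,8H-pyrano[2,3-f]chromene-4,8-dione (cis) | CCC[C@@H]1CC(=O)Oc2cc(OC(C)(C)C=C)c3c(c21)O[C@@H](C)[C@@H](C)C3=O | intermediate (not isolated)
13 | (2S,3S,10R)-2,3-dimethyl-5-[(2-methylbut-3-en-2-yl)oxy]-10-propyl-2,3,9,10-tetrahydro-4H,8H-pyrano[2,3-f]chromene-4,8-dione (trans) | CCC[C@@H]1CC(=O)Oc2cc(OC(C)(C)C=C)c3c(c21)O[C@@H](C)[C@H](C)C3=O | intermediate
14 | (2S,3S,10R)-5-hydroxy-2,3-dimethyl-6-(3-methylbut-2-en-1-yl)-10-propyl-2,3,9,10-tetrahydro-4H,8H-pyrano[2,3-f]chromene-4,8-dione | CCC[C@@H]1CC(=O)Oc2c(CC=C(C)C)c(O)c3c(c21)O[C@@H](C)[C@H](C)C3=O | intermediate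
15 | methanol | CO | starting material
16 | methyl (3R)-3-[(2S,3S)-5,7-dihydroxy-2,3-dimethyl-6-(3-methylbut-2-en-1-yl)-4-oxo-3,4-dihydro-2H-chromen-8-yl]hexanoate | CCC[C@H](CC(=O)OC)c1c(O)c(CC=C(C)C)c(O)c2c1O[C@@H](C)[C@H](C)C2=O | target

**Total step count:** 8. **Longest linear sequence:** 8 steps.

**Steps most likely to fail**

Step 6. In the rhodium stage the tertiary allyl ether may shift or ionise prematurely, and C–H activation at the doubly ortho-substituted aldehyde may be sluggish. In the amine stage facial discrimination may be insufficient, or the aryl lactone may acylate the alkaloid hydroxyl. C2 integrity may also be lost by retro-addition during the C3 equilibration. The fallback closes the ring by a stereospecific SN2 reaction of a reagent-controlled aldol; it sets out from 9 and comes back at 13. Addition of diethylzinc to 9 (Et2Zn, Ti(OiPr)4, toluene, 0 °C) should give the benzylic alcohol (4R)-5-hydroxy-6-(1-hydroxypropyl)-7-[(2-methylbut-3-en-2-yl)oxy]-4-propylchroman-2-one F1. Oxidation with MnO2 (CH2Cl2, 20 °C) should give the propionyl ketone (4R)-5-hydroxy-7-[(2-methylbut-3-en-2-yl)oxy]-6-propanoyl-4-propylchroman-2-one F2. A syn-selective boron aldol addition to acetaldehyde (Ipc2BOTf of the antipode that delivers the 3R carbinol, iPr2NEt, CH2Cl2, −78 °C, oxidative work-up) should give the β-hydroxy ketone (4R)-5-hydroxy-6-[(3R)-3-hydroxy-2-methylbutanoyl]-7-[(2-methylbut-3-en-2-yl)oxy]-4-propylchroman-2-one F3. Mitsunobu cyclisation (PPh3, diisopropyl azodicarboxylate, THF, 0 °C) should then displace the activated carbinol by the neighbouring phenol with inversion to give the 2S chromanone as a mixture of C3 epimers, which Et3N equilibrates to 13.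

Step 3. The two phenols may not be discriminated well enough, and over-alkylation may occur. The fallback installs the ether before the positions are differentiated; it sets out from 1 and comes back at 6. Mono-alkylation of 1 (used in excess) with 5 (K2CO3, KI, CuI, acetone) should give 5-[(2-methylbut-3-yn-2-yl)oxy]benzene-1,3-diol F4. The iminium-catalysed Friedel–Crafts alkylation/hemiacetalisation with 2 (conditions of step 1) should then take place between the two hydroxyl groups, the positions next to the tertiary ether being shielded, to give the lactol (4R)-7-[(2-methylbut-3-yn-2-yl)oxy]-4-propylchromane-2,5-diol F5. The transfer dehydrogenation of step 2 should then give 6.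

Step 1. The threefold nucleophile may be alkylated repeatedly, 1,2-addition with condensation to 2H-chromenes may compete, and an uncatalysed background reaction may erode the enantioselectivity. The fallback builds the lactone at the coumarin oxidation level and sets the stereocentre by conjugate reduction; it sets out from 1 and comes back at 4. Pechmann condensation of 1 with ethyl 3-oxohexanoate (CF3SO3H, 0 °C to 20 °C) should give 5,7-dihydroxy-4-propyl-2H-chromen-2-one F6. Copper hydride conjugate reduction (Cu(OAc)2·H2O, DTBM-SEGPHOS of the antipode that gives the R lactone, (EtO)2MeSiH, t-BuOH, toluene, 0 °C; then NH4F and dilute HCl to cleave silyl ethers and close the lactone) should then give 4.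

**Further compounds**
F1 | step 6 | (4R)-5-hydroxy-6-(1-hydroxypropyl)-7-[(2-methylbut-3-en-2-yl)oxy]-4-propylchroman-2-one | CCC[C@@H]1CC(=O)Oc2cc(OC(C)(C)C=C)c(C(O)CC)c(O)c21
F2 | step 6 | (4R)-5-hydroxy-7-[(2-methylbut-3-en-2-yl)oxy]-6-propanoyl-4-propylchroman-2-one | CCC[C@@H]1CC(=O)Oc2cc(OC(C)(C)C=C)c(C(=O)CC)c(O)c21
F3 | step 6 | (4R)-5-hydroxy-6-[(3R)-3-hydroxy-2-methylbutanoyl]-7-[(2-methylbut-3-en-2-yl)oxy]-4-propylchroman-2-one | CCC[C@@H]1CC(=O)Oc2cc(OC(C)(C)C=C)c(C(=O)C(C)[C@@H](C)O)c(O)c21
F4 | step 3 | 5-[(2-methylbut-3-yn-2-yl)oxy]benzene-1,3-diol | Oc1cc(O)cc(OC(C)(C)C#C)c1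
F5 | step 3 | (4R)-7-[(2-methylbut-3-yn-2-yl)oxy]-4-propylchromane-2,5-diol | CCC[C@@H]1CC(O)Oc2cc(OC(C)(C)C#C)cc(O)c21
F6 | step 1 | 5,7-dihydroxy-4-propyl-2H-chromen-2-one | CCCC1=CC(=O)Oc2cc(O)cc(O)c12
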